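The constants are made up; the rest is arithmetic.

The vessel is closed and stirred; in it the starting material and the partner couple to the target and to both isomers, while the partner also decays by itself.

starting material 20 mM; partner 1.10 equiv; time 2.0 min

    starting material + partner → target (k1 = 1.3 L mol⁻¹ s⁻¹)
    starting material + partner → isomer of the product (k2 = 0.71 L mol⁻¹ s⁻¹)
    starting material + partner → second isomer (k3 = 0.65 L mol⁻¹ s⁻¹)
    crystals ⇌ target, rate k4*(cs4 - [target]) while solid is left; crystals form when [target] > cs4 (cs4 = 8.2 mM, k4 = 0.66 s⁻¹)
    partner → decomposed reagent (k5 = 0.038 s⁻¹)

- target and crystals together at 2.0 min, in percent of the starting material charged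
- concentration of target in solution at 2.0 min, in percent of saturation

We count turnovers, one turnover being the coupling that lowers c(starting material) by a factor e. The couplings share one rate form, so the target takes 48.9% of the conversion at any moment. We call the break-even concentration c_even 14.3 mM the c(starting material) at which the partner goes equally to coupling and to decay, which means that each turnover costs c_even of partner as decomposed reagent. Decay by itself leaves 1.05% of the partner's charge by 2.0 min, so we balance the charge of 22.0 mM against conversion plus decay with c(partner) near zero. Linearising gives 0.642 turnovers and one Newton step gives 0.777, hence y of 26.4% and 5.28 mM of target, which is less than 8.2 mM, so we expect 64.4% of saturation.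

The forecast, slightly above us, gives 26.5% and 64.6%, reasoning that “This is below 8.2 mM, so no crystals form.”

The simulation gives 26.5% and 64.6%, and at 2.00 min this flask holds 45.8% of the starting material charged beside 0.0399% of the partner's charge: the partner, though charged in excess, is the limiting reagent. The decomposed reagent of this flask, 11.2 mM, divided by c_even counts 0.783 turnovers. In the neighbour flask with 50 mM of starting material, 18.6 mM of decomposed reagent over the same c_even counts 1.30 turnovers, which reckons to 27.2% of starting material left and 35.6% for y, and that flask stood at 27.2% and 35.6%.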